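**Retrosynthetic overview**
- The TIPS ether on the syringyl phenol is removed last. Before that, the only ring that is built, the trans-2,3-dihydro-1,4-dioxine ring, is closed by intramolecular Pd-catalysed aryl C–O coupling of a threo 1-aryl-2-(2-bromoaryloxy)propan-1-ol, with retention at both stereocentres. Both benzene rings are bought.
- The C-methyl group comes from CH2OH (tosylate, then hydride) of a 1,3-diol obtained by reductive removal of an Evans auxiliary.
- Key C–C bond (C2–C3 of the dioxane): Evans boron syn-aldol between an N-(aryloxyacetyl)-(S)-4-benzyloxazolidinone and O-TIPS-syringaldehyde, which sets both stereocentres.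
- The aryloxyacetic acid comes from 5-bromovanillin: O-alkylation with methyl bromoacetate, Julia–Kocienski olefination to the (E)-propenyl group, saponification.

Assumption: the SMILES is read as the trans-(2R,3R) isomer, and that enantiomer is made.

**Route**

Step 1
Reactants: 1 5-bromovanillin (3-bromo-4-hydroxy-5-methoxybenzaldehyde); 2 methyl bromoacetate
Product: 3 methyl 2-(2-bromo-4-formyl-6-methoxyphenoxy)acetate
Conditions: K2CO3, DMF, rt
Reagents that add atoms: none
Why: Williamson ether synthesis in which the phenoxide, made more acidic by the para-formyl group, displaces bromide from the activated α-bromo ester without touching the aldehyde.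

Step 2
Reactants: 4 1-phenyl-1H-tetrazole-5-thiol; 5 iodoethane
Product: 6 5-(ethylsulfanyl)-1-phenyl-1H-tetrazole
Conditions: K2CO3, acetone, reflux
Reagents that add atoms: none
Why: SN2 S-alkylation of the soft thiolate on a primary iodide gives the thioether cleanly.

Step 3
Reactants: 6 5-(ethylsulfanyl)-1-phenyl-1H-tetrazole
Product: 7 5-(ethylsulfonyl)-1-phenyl-1H-tetrazole
Conditions: 30% H2O2, (NH4)6Mo7O24·4H2O (cat), EtOH, 0 °C → rt
Reagents that add atoms: hydrogen peroxide, OO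
Why: Molybdate-catalysed peroxide oxidation of a sulfide to the sulfone is the standard entry to Julia–Kocienski reagents and the tetrazole is inert to it.

Step 4
Reactants: 7 5-(ethylsulfonyl)-1-phenyl-1H-tetrazole; 3 methyl 2-(2-bromo-4-formyl-6-methoxyphenoxy)acetate
Product: 9 methyl 2-{2-bromo-6-methoxy-4-[(E)-prop-1-enyl]phenoxy}acetate, via potassium sulfonyl carbanion 8 (not isolated)
Conditions: 7, KN(SiMe3)2, DME, −60 °C; then 3, −60 °C → rt; sat aq NH4Cl
Reagents that add atoms: none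
Why: Julia–Kocienski olefination, in which the sulfonyl carbanion adds to the aryl aldehyde and the adduct collapses by Smiles rearrangement with loss of SO2 and tetrazololate to give the (E)-propenyl arene (E:Z expected ≥95:5) while the ester survives at low temperature.

Step 5
Reactants: 9 methyl 2-{2-bromo-6-methoxy-4-[(E)-prop-1-enyl]phenoxy}acetate
Product: 10 2-{2-bromo-6-methoxy-4-[(E)-prop-1-enyl]phenoxy}acetic acid
Conditions: LiOH, THF/H2O, 0 °C → rt; 1 M HCl to pH 2; recrystallise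
Reagents that add atoms: lithium hydroxide, [Li+].[OH-]
Why: Ester saponification under mild base leaves the aryl bromide and the styrene untouched, and recrystallising the acid removes traces of the Z isomer.

Step 6
Reactants: 10 2-{2-bromo-6-methoxy-4-[(E)-prop-1-enyl]phenoxy}acetic acid; 11 (S)-4-benzyloxazolidin-2-one
Product: 13 (4S)-4-benzyl-3-(2-{2-bromo-6-methoxy-4-[(E)-prop-1-enyl]phenoxy}acetyl)oxazolidin-2-one, via mixed pivalic anhydride 12 (not isolated)
Conditions: PivCl, Et3N, THF, −20 °C; then 11, LiCl, −20 °C → rt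
Reagents that add atoms: none
Why: N-acylation of the Evans auxiliary through a mixed anhydride, in which the oxazolidinone attacks the less hindered aryloxyacetyl carbonyl under base-only conditions that spare the acid-sensitive propenyl arene, with no stereocentre made or disturbed.

Step 7
Reactants: 14 syringaldehyde (4-hydroxy-3,5-dimethoxybenzaldehyde)
Product: 15 3,5-dimethoxy-4-(triisopropylsilyloxy)benzaldehyde
Conditions: TIPSCl, imidazole, DMF, rt
Reagents that add atoms: triisopropylsilyl chloride (TIPSCl), CC(C)[Si](Cl)(C(C)C)C(C)C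
Why: Silyl ether formation gives a bulky phenol protecting group, flanked by two methoxy groups, that withstands boron triflate, hydrides and carbonate base and is removed by fluoride at the end.

Step 8
Reactants: 13 (4S)-4-benzyl-3-(2-{2-bromo-6-methoxy-4-[(E)-prop-1-enyl]phenoxy}acetyl)oxazolidin-2-one; 15 3,5-dimethoxy-4-(triisopropylsilyloxy)benzaldehyde
Product: 18 (4S)-4-benzyl-3-[(2S,3R)-2-{2-bromo-6-methoxy-4-[(E)-prop-1-enyl]phenoxy}-3-[3,5-dimethoxy-4-(triisopropylsilyloxy)phenyl]-3-hydroxypropanoyl]oxazolidin-2-one, via dibutylboron Z-enolate 16 (not isolated), via dibutylboron aldolate 17 (not isolated)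
Conditions: Bu2BOTf, Et3N, CH2Cl2, −78 → 0 °C; then 15, −78 → 0 °C; pH 7 buffer, MeOH, 30% H2O2, 0 °C
Reagents that add atoms: none
Why: Evans boron syn-aldol, in which the Z-boron enolate reacts through a closed Zimmerman–Traxler chair with the aldehyde approaching the enolate face opposite the benzyl group of the dipole-opposed (S)-oxazolidinone, giving the 2,3-syn adduct with C2 = S and C3 = R and forming the key C–C bond.

Step 9
Reactants: 18 the syn aldol adduct
Product: 19 (1R,2R)-2-{2-bromo-6-methoxy-4-[(E)-prop-1-enyl]phenoxy}-1-[3,5-dimethoxy-4-(triisopropylsilyloxy)phenyl]propane-1,3-diol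
Conditions: LiBH4, MeOH (1 equiv), THF, 0 °C
Reagents that add atoms: none
Why: Reductive cleavage of the N-acyloxazolidinone by hydride attack at the exocyclic carbonyl gives the primary alcohol and returns the auxiliary, with both stereocentres untouched (the C2 descriptor changes from S to R only because CH2OH ranks below the carbinol carbon).

Step 10
Reactants: 19 the threo 1,3-diol
Product: 20 (2R,3R)-2-{2-bromo-6-methoxy-4-[(E)-prop-1-enyl]phenoxy}-3-[3,5-dimethoxy-4-(triisopropylsilyloxy)phenyl]-3-hydroxypropyl 4-methylbenzenesulfonate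
Conditions: TsCl, pyridine, CH2Cl2, 0 °C → rt
Reagents that add atoms: 4-toluenesulfonyl chloride (TsCl), Cc1ccc(cc1)S(Cl)(=O)=O
Why: Chemoselective sulfonylation of the unhindered primary hydroxyl over the hindered secondary benzylic one.

Step 11
Reactants: 20 the primary tosylate
Product: 21 (1R,2R)-2-{2-bromo-6-methoxy-4-[(E)-prop-1-enyl]phenoxy}-1-[3,5-dimethoxy-4-(triisopropylsilyloxy)phenyl]propan-1-ol
Conditions: LiEt3BH, THF, 0 °C → rt
Reagents that add atoms: none
Why: SN2 hydride displacement of the primary tosylate turns CH2OTs into CH3 at a temperature at which the aryl bromide, the aryl silyl ether and both stereocentres are left alone.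

Step 12
Reactants: 21 the threo bromo alcohol
Product: 22 (2R,3R)-2-[3,5-dimethoxy-4-(triisopropylsilyloxy)phenyl]-5-methoxy-3-methyl-7-[(E)-prop-1-enyl]-2,3-dihydro-1,4-benzodioxine
Conditions: Pd(OAc)2 (5 mol %), 2-(di-tert-butylphosphino)-1,1'-binaphthyl (6 mol %), Cs2CO3, toluene, 80 °C
Reagents that add atoms: none
Why: Intramolecular Buchwald-type Pd-catalysed C–O cross-coupling, in which zerovalent palladium inserts into the C–Br bond ortho to the ether oxygen and the bulky biaryl phosphine drives C–O reductive elimination to close the six-membered ring without breaking any bond to a stereocentre, so the threo (1R,2R) alcohol gives the trans (2R,3R) ring with retention.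

Step 13
Reactants: 22 the TIPS-protected benzodioxine
Product: 23 2,6-dimethoxy-4-{(2R,3R)-5-methoxy-3-methyl-7-[(E)-prop-1-enyl]-2,3-dihydro-1,4-benzodioxin-2-yl}phenol (target)
Conditions: Bu4NF, AcOH, THF, 0 °C
Reagents that add atoms: none
Why: Fluoride-mediated desilylation of the aryl silyl ether, buffered with acetic acid so the freed para-hydroxybenzyl ether never meets strong base, leaves the alkene and both stereocentres intact.

**Compound list**
1 | 5-bromovanillin (3-bromo-4-hydroxy-5-methoxybenzaldehyde) | O=Cc1cc(Br)c(O)c(OC)c1 | starting material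
2 | methyl bromoacetate | COC(=O)CBr | starting material
3 | methyl 2-(2-bromo-4-formyl-6-methoxyphenoxy)acetate | COC(=O)COc1c(Br)cc(C=O)cc1OC | intermediate
4 | 1-phenyl-1H-tetrazole-5-thiol | Sc1nnnn1-c1ccccc1 | starting material
5 | iodoethane | CCI | starting material
6 | 5-(ethylsulfanyl)-1-phenyl-1H-tetrazole | CCSc1nnnn1-c1ccccc1 | intermediate
7 | 5-(ethylsulfonyl)-1-phenyl-1H-tetrazole | CCS(=O)(=O)c1nnnn1-c1ccccc1 | intermediate
8 | potassium 1-[(1-phenyl-1H-tetrazol-5-yl)sulfonyl]ethanide | C[CH-]S(=O)(=O)c1nnnn1-c1ccccc1.[K+] | intermediate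
9 | methyl 2-{2-bromo-6-methoxy-4-[(E)-prop-1-enyl]phenoxy}acetate | C/C=C/c1cc(Br)c(OCC(=O)OC)c(OC)c1 | intermediate
10 | 2-{2-bromo-6-methoxy-4-[(E)-prop-1-enyl]phenoxy}acetic acid | C/C=C/c1cc(Br)c(OCC(=O)O)c(OC)c1 | intermediate
11 | (S)-4-benzyloxazolidin-2-one | O=C1N[C@@H](Cc2ccccc2)CO1 | starting material
12 | 2-{2-bromo-6-methoxy-4-[(E)-prop-1-enyl]phenoxy}acetic pivalic anhydride | C/C=C/c1cc(Br)c(OCC(=O)OC(=O)C(C)(C)C)c(OC)c1 | intermediate
13 | (4S)-4-benzyl-3-(2-{2-bromo-6-methoxy-4-[(E)-prop-1-enyl]phenoxy}acetyl)oxazolidin-2-one | C/C=C/c1cc(Br)c(OCC(=O)N2C(=O)OC[C@@H]2Cc2ccccc2)c(OC)c1 | intermediate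
14 | syringaldehyde (4-hydroxy-3,5-dimethoxybenzaldehyde) | COc1cc(C=O)cc(OC)c1O | starting material
15 | 3,5-dimethoxy-4-(triisopropylsilyloxy)benzaldehyde | COc1cc(C=O)cc(OC)c1O[Si](C(C)C)(C(C)C)C(C)C | intermediate
16 | dibutylboron (Z)-enolate of 13 | CCCCB(CCCC)O/C(=C\Oc1c(Br)cc(/C=C/C)cc1OC)N1C(=O)OC[C@@H]1Cc1ccccc1 | intermediate
17 | O-dibutylboryl aldolate of 18 | O=C(N1C(=O)OC[C@@H]1Cc1ccccc1)[C@@H](Oc1c(Br)cc(/C=C/C)cc1OC)[C@H](OB(CCCC)CCCC)c1cc(OC)c(O[Si](C(C)C)(C(C)C)C(C)C)c(OC)c1 | intermediate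
18 | (4S)-4-benzyl-3-[(2S,3R)-2-{2-bromo-6-methoxy-4-[(E)-prop-1-enyl]phenoxy}-3-[3,5-dimethoxy-4-(triisopropylsilyloxy)phenyl]-3-hydroxypropanoyl]oxazolidin-2-one | O=C(N1C(=O)OC[C@@H]1Cc1ccccc1)[C@@H](Oc1c(Br)cc(/C=C/C)cc1OC)[C@H](O)c1cc(OC)c(O[Si](C(C)C)(C(C)C)C(C)C)c(OC)c1 | intermediate
19 | (1R,2R)-2-{2-bromo-6-methoxy-4-[(E)-prop-1-enyl]phenoxy}-1-[3,5-dimethoxy-4-(triisopropylsilyloxy)phenyl]propane-1,3-diol | OC[C@@H](Oc1c(Br)cc(/C=C/C)cc1OC)[C@H](O)c1cc(OC)c(O[Si](C(C)C)(C(C)C)C(C)C)c(OC)c1 | intermediate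
20 | (2R,3R)-2-{2-bromo-6-methoxy-4-[(E)-prop-1-enyl]phenoxy}-3-[3,5-dimethoxy-4-(triisopropylsilyloxy)phenyl]-3-hydroxypropyl 4-methylbenzenesulfonate | Cc1ccc(cc1)S(=O)(=O)OC[C@@H](Oc1c(Br)cc(/C=C/C)cc1OC)[C@H](O)c1cc(OC)c(O[Si](C(C)C)(C(C)C)C(C)C)c(OC)c1 | intermediate
21 | (1R,2R)-2-{2-bromo-6-methoxy-4-[(E)-prop-1-enyl]phenoxy}-1-[3,5-dimethoxy-4-(triisopropylsilyloxy)phenyl]propan-1-ol | C[C@@H](Oc1c(Br)cc(/C=C/C)cc1OC)[C@H](O)c1cc(OC)c(O[Si](C(C)C)(C(C)C)C(C)C)c(OC)c1 | intermediate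
22 | (2R,3R)-2-[3,5-dimethoxy-4-(triisopropylsilyloxy)phenyl]-5-methoxy-3-methyl-7-[(E)-prop-1-enyl]-2,3-dihydro-1,4-benzodioxine | C/C=C/c1cc(OC)c2c(c1)O[C@H](c1cc(OC)c(O[Si](C(C)C)(C(C)C)C(C)C)c(OC)c1)[C@@H](C)O2 | intermediate
23 | 2,6-dimethoxy-4-{(2R,3R)-5-methoxy-3-methyl-7-[(E)-prop-1-enyl]-2,3-dihydro-1,4-benzodioxin-2-yl}phenol | C/C=C/c1cc(OC)c2c(c1)O[C@H](c1cc(OC)c(O)c(OC)c1)[C@@H](C)O2 | target

**Step count and risks**
Total: 13 steps. Longest linear sequence: 11 steps (2, 3, 4, 5, 6, 8, 9, 10, 11, 12, 13); 10 steps counted from 5-bromovanillin.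

Most likely to fail, step 12 (ring-closing C–O coupling). The secondary benzylic palladium alkoxide can undergo β-hydride elimination, giving ketone and debrominated arene. The fallback sets out from 21. Miyaura borylation (B2pin2, Pd(dppf)Cl2, KOAc, dioxane, 90 °C) gives (1R,2R)-1-[3,5-dimethoxy-4-(triisopropylsilyloxy)phenyl]-2-{2-methoxy-4-[(E)-prop-1-enyl]-6-(4,4,5,5-tetramethyl-1,3,2-dioxaborolan-2-yl)phenoxy}propan-1-ol F1. Oxidation with NaBO3·4H2O in THF/H2O gives the phenol 2-{[(1R,2R)-1-[3,5-dimethoxy-4-(triisopropylsilyloxy)phenyl]-1-hydroxypropan-2-yl]oxy}-3-methoxy-5-[(E)-prop-1-enyl]phenol F2. F2 is closed by acid (BF3·OEt2, CH2Cl2, −78 → −30 °C) through the para-silyloxybenzyl cation. C3 is unaffected and the diequatorial trans ring is the thermodynamically favoured product, with any minor cis isomer removed by chromatography; the route is rejoined at 22.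

Second, step 8 (aldol). The deactivated, electron-rich aldehyde and the bulky 2,6-disubstituted aryloxy enolate may give low conversion or eroded selectivity. The fallback sets out from 10, which is coupled (EDC·HCl, DMAP, CH2Cl2) with (S)-4-benzyl-1,3-thiazolidine-2-thione to give (4S)-4-benzyl-3-(2-{2-bromo-6-methoxy-4-[(E)-prop-1-enyl]phenoxy}acetyl)-1,3-thiazolidine-2-thione F3. Its chlorotitanium enolate (TiCl4 1.05 equiv, iPr2NEt 1.1 equiv, N-methyl-2-pyrrolidinone 1.1 equiv, CH2Cl2, −78 → 0 °C) adds to 15 in the same Evans-syn sense to give the (2S,3R) thioimide adduct F4. NaBH4 in THF/H2O cleaves the labile thioimide and the route is rejoined at 19.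

Third, step 11 (tosylate to methyl). The neighbouring alkoxide can close to an oxetane, and hydride can attack sulfur or slowly remove the aryl bromine. The fallback sets out from 19. The primary hydroxyl is converted selectively (PPh3, I2, imidazole, THF, 0 °C) into (1R,2S)-2-{2-bromo-6-methoxy-4-[(E)-prop-1-enyl]phenoxy}-1-[3,5-dimethoxy-4-(triisopropylsilyloxy)phenyl]-3-iodopropan-1-ol F5 (same spatial arrangement; the C2 descriptor changes because CH2I outranks the carbinol carbon). The iodide is reduced with NaBH4 in DMSO at rt, which leaves the aryl bromide alone, and the route is rejoined at 21, bypassing 20.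

**Further compounds**
F1 | step 12 | (1R,2R)-1-[3,5-dimethoxy-4-(triisopropylsilyloxy)phenyl]-2-{2-methoxy-4-[(E)-prop-1-enyl]-6-(4,4,5,5-tetramethyl-1,3,2-dioxaborolan-2-yl)phenoxy}propan-1-ol | C[C@@H](Oc1c(B2OC(C)(C)C(C)(C)O2)cc(/C=C/C)cc1OC)[C@H](O)c1cc(OC)c(O[Si](C(C)C)(C(C)C)C(C)C)c(OC)c1
F2 | step 12 | 2-{[(1R,2R)-1-[3,5-dimethoxy-4-(triisopropylsilyloxy)phenyl]-1-hydroxypropan-2-yl]oxy}-3-methoxy-5-[(E)-prop-1-enyl]phenol | C[C@@H](Oc1c(O)cc(/C=C/C)cc1OC)[C@H](O)c1cc(OC)c(O[Si](C(C)C)(C(C)C)C(C)C)c(OC)c1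
F3 | step 8 | (4S)-4-benzyl-3-(2-{2-bromo-6-methoxy-4-[(E)-prop-1-enyl]phenoxy}acetyl)-1,3-thiazolidine-2-thione | C/C=C/c1cc(Br)c(OCC(=O)N2C(=S)SC[C@@H]2Cc2ccccc2)c(OC)c1
F4 | step 8 | (2S,3R)-1-[(4S)-4-benzyl-2-thioxo-1,3-thiazolidin-3-yl]-2-{2-bromo-6-methoxy-4-[(E)-prop-1-enyl]phenoxy}-3-[3,5-dimethoxy-4-(triisopropylsilyloxy)phenyl]-3-hydroxypropan-1-one | O=C(N1C(=S)SC[C@@H]1Cc1ccccc1)[C@@H](Oc1c(Br)cc(/C=C/C)cc1OC)[C@H](O)c1cc(OC)c(O[Si](C(C)C)(C(C)C)C(C)C)c(OC)c1
F5 | step 11 | (1R,2S)-2-{2-bromo-6-methoxy-4-[(E)-prop-1-enyl]phenoxy}-1-[3,5-dimethoxy-4-(triisopropylsilyloxy)phenyl]-3-iodopropan-1-ol | IC[C@@H](Oc1c(Br)cc(/C=C/C)cc1OC)[C@H](O)c1cc(OC)c(O[Si](C(C)C)(C(C)C)C(C)C)c(OC)c1
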